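## Structural features

2-O-Acetylzeylenone is a single carbocycle with no second ring: a cyclohex-4-en-6-one, numbered here C1 (quaternary carbinol carrying the exocyclic C7H2–OBz), C2 (CHOAc), C3 (CHOBz), C4=C5 and C6 (ketone). The three stereocentres C1, C2 and C3 are contiguous, (1S,2S,3R): O1 and O2 are cis, O2 and O3 are trans, C3 is allylic and C1 is alpha to the ketone. Four neighbouring oxygens carry three different states (O1 free, O2 acetyl, O3 and O7 benzoyl), so acyl migration among them is a constant threat. The fragile parts are the gamma-acyloxy enone, which eliminates and aromatises under base, the alpha-ketol at C1/C6, and the acetate, which is best put on last. The real difficulty is double: the tetrasubstituted carbinol C1 must be set against C2, and O2 must be told apart from O3 although both are secondary. The key step uses the fact that C4=C5 is the only ring bond with neither a stereocentre nor a heteroatom, so the ring can be closed there by alkene metathesis once C1–C3 and C7 are in place; the trans C2/C3 diol is the threo diol of (2S,3S)-tartaric acid. A second feature is used after ring closure: because O1/O2 are cis and O2/O3 trans on the ring, an isopropylidene ketal prefers O1/O2 and so sets O3 free selectively.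

## Logic of the disconnections

19 is cut at the O2–acetyl bond to 17 and 18. The acetate is the most labile and most migration-prone group, so it goes on last. The forward step must acylate the secondary O2 and leave the tertiary, ketone-flanked O1 alone; the steric difference is large.

17 is cut at the O7–benzoyl bond to 16 and 14. This removes one of two like esters and leaves a primary hydroxyl beside a hindered secondary and a tertiary one. The forward step needs primary-selective acylation at low temperature.

16 is cut at the two ketal C–O bonds on O1/O2 and at the O7–CH2 acetal bond, leading to 15. Both groups are acid-labile and fall in one operation, so three hydroxyls are masked by two groups. The acid must not move or cleave the O3 benzoate.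

15 is cut at the O3–benzoyl bond to 13 and 14. O3–H is the only free hydroxyl in 13, so no selectivity is asked of the forward step.

13 is traced to 12 by moving the ketal: the O1–C(ketal) bond is cut and the O3–C(ketal) bond restored. This is the device that distinguishes O2 from O3 without a selective acylation, and it puts the ketal back where the tartrate had it. The forward step needs thermodynamic control under acid, with O7 blocked by a group that survives acid and cannot itself enter a ketal.

12 is cut at C4=C5 to the acyclic dienone 11. The cut removes the ring and no stereocentre, and leaves two terminal alkenes. The forward step must close a six-membered ring trans-fused to a dioxolane, next to a free tertiary hydroxyl, faster than the vinyl ketone oligomerises.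

11 is cut at C1–C6 to ketone 8 and the three-carbon acryloyl anion equivalent 9, passing through 10. This removes the C1 stereocentre, so 8 holds only the two tartrate centres. The forward addition must take the Felkin–Anh face (1S), and the unmasking of the ketone must spare the dioxolane and the O7 acetal.

8 is cut at C1–C7 to amide 6 and the alkoxymethyl donor 7. C7 and its protected oxygen arrive in one step. The forward step needs a single addition that stops at the ketone, and no epimerisation at C2.

6 is related to ester 4 and amine salt 5 by the amide C–N bond, a functional-group change to an acyl donor that stops at the ketone stage.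

4 is cut at the terminal C=C of the C3 vinyl group and taken back, through aldehyde 3, to diester 1 and phosphonium salt 2. Because 1 is C2-symmetric, either ester gives the same product. The (4S,5S) centres of 1 become C2 (S) and C3 (R; the descriptor changes only because vinyl ranks below C2). The forward step must reduce one ester only.

## Other disconnections considered

Alternative 1: The cut is the C2–O2 bond of an O1/O2-bridged intermediate, back to the achiral cross-conjugated p-quinol A1. In the forward key step the tertiary hydroxyl of A1 is esterified in the flask by an arylboronic acid; under a chiral tertiary amine–thiourea catalyst the boron-bound hydroxyl adds to one of the two enantiotopic enone beta-carbons, giving the cis-fused dioxaborolane A2.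
- In its favour: the absolute configuration comes from a catalyst and no chiral pool is needed. C1 and the cis O1/O2 pair are set in one step by a five-membered tether, which is better than the open-chain 1,2-induction of step 4. The C7 benzoate is present from the start, also better. O2 is tied to O1 and so distinguished from every other oxygen, which equals what 13 achieves.
- Against it here: A2 has the carbonyl at C4, the alkene at C5=C6 and a methylene at C3, whereas the target needs the ketone at C6, the alkene at C4=C5 and an oxygen at C3 trans to O2. That means a 1,3-transposition of the enone (reduction, allylic shift, re-oxidation) and an oxygenation at C3, each with its own regio- and stereochemical question. The enantioselectivity would rest on the catalyst rather than on the substrate.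
- Comparison: structurally A2 solves C1/C2 more elegantly but leaves the ring at the wrong oxidation pattern, while 12 has every ring carbon at its final oxidation level. Mechanistically both key steps are catalytic and mild. In step economy Alternative 1 should be shorter before its key step (about 2 steps against 4) and clearly longer after it.

Alternative 2: The cut is at the C3–O and C6–O bonds, back to the brominated cyclohexadiene cis-diol acetonide A3 of microbial arene dihydroxylation. The forward key step is a sensitised photo-oxygenation: the [4+2] addition across C3 and C6 on the face anti to the ketal gives the bridgehead-bromo endoperoxide A4. Cleavage of the O–O bond with loss of bromide from C6 would then give the gamma-hydroxy enone A5.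
- In its favour: O1/O2 cis come from the enzyme, O3 trans from the facial bias of a rigid bicycle, and the C6 ketone from the bromine, so three oxygenated ring carbons and the enone arrive in about 3 steps. On step count to this stage and on the certainty of the C2/C3 relationship it is the equal or the better of the chosen plan. A5 is 13 without the C7 branch, so O3 is already distinguished, which is equal.
- Against it here: C1 of A5 bears hydrogen where the target has C7. The quaternary centre would have to be made late, by C-hydroxymethylation of an enolate that sits inside the ketal, has O2 as a beta leaving group and a gamma oxygen, and is therefore prone to elimination and aromatisation. The photochemical step and the labile bromo peroxide add handling problems.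
- Comparison: the chosen plan makes the C1–C7 bond before the ring exists, on a robust acyclic ketone. Alternative 2 is shorter on paper, but its one remaining carbon–carbon bond is its weakest point.

Alternative 3: The cut is the C1–C6 ring bond together with the pyran C5–O bond, back to the gluco-configured 2-benzoyloxy glycal A6 with a vinyl group on sugar C5. The forward key step is a thermal [3,3] Claisen rearrangement of the allyl vinyl ether inside the pyran, which should give the cyclohexene aldehyde A7 with C4=C5 and C7 (as CHO) in place.
- In its favour: C2 and C3 come straight from the sugar. C1 would be set by suprafacial chirality transfer from sugar C5 through a bicyclic boat-like transition state, which is better controlled than the Felkin–Anh addition of step 4. The three final acyl groups can ride through, the O1 benzoate being expected to shift to O7 once the aldehyde is reduced; this avoids the five-step end-game of the chosen plan and is a point where the alternative is better.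
- Against it here: A7 still has C6 as a methylene and C7 as an aldehyde, so an allylic oxidation at C6 (in competition with the C3–H) and a reduction are needed. The rearrangement needs high temperature in the presence of an allylic benzoate, which may itself undergo an acyl shift or elimination. Making A6 requires three hexose oxygens with two different acyl groups and a one-carbon extension at sugar C6, a long protecting-group sequence.
- Comparison: structurally A7 is closer to the target in its ester pattern and further in its ring oxidation level. Mechanistically a concerted, stereospecific rearrangement stands against a catalytic, mild but stereochemically silent metathesis. In step economy the work before the key step is expected to outweigh the shorter end-game.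

Key step: step 5

Remark on the chemistry: ring atoms are numbered as in the target (C1 quaternary carbinol, C2, C3, C4=C5, C6 ketone, C7 exocyclic CH2). O7 is carried as a methoxymethyl ether because it arrives in one step as LiCH2OCH2OCH3, cannot migrate to the neighbouring tertiary alkoxide, and survives the acid-catalysed ketal shift of step 6.

## Route

Step 1
Reactants: 1 dimethyl (4S,5S)-2,2-dimethyl-1,3-dioxolane-4,5-dicarboxylate (dimethyl 2,3-O-isopropylidene-D-tartrate); 2 methyltriphenylphosphonium bromide
Product: 4 methyl (4S,5R)-5-ethenyl-2,2-dimethyl-1,3-dioxolane-4-carboxylate, via aldehyde ester 3 (not isolated)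
Conditions: iBu2AlH (1.05 equiv), toluene, −78 °C, 2 h; then Ph3P=CH2 (2.5 equiv, from 2 and KN(SiMe3)2 in THF), −78 °C → rt; aq. potassium sodium tartrate
Reagents that add atoms: methyltriphenylphosphonium bromide (2), C[P+](c1ccccc1)(c1ccccc1)c1ccccc1.[Br-]
Why: Partial ester reduction stops at the tetrahedral aluminium hemiacetal at −78 °C, and the C2-symmetry of 1 makes the two esters equivalent, so only over-reduction is at stake. The hemiacetal releases aldehyde 3 to the ylide (Wittig methylenation); the trans-dioxolane is the thermodynamic isomer, so the alpha-stereocentre should survive.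

Step 2
Reactants: 4 methyl (4S,5R)-5-ethenyl-2,2-dimethyl-1,3-dioxolane-4-carboxylate; 5 N,O-dimethylhydroxylamine hydrochloride
Product: 6 (4S,5R)-5-ethenyl-N-methoxy-N,2,2-trimethyl-1,3-dioxolane-4-carboxamide
Conditions: 5 (1.5 equiv), iPrMgCl (3.0 equiv), THF, −20 → 0 °C
Reagents that add atoms: N,O-dimethylhydroxylamine hydrochloride (5), CNOC.Cl
Why: Aminolysis of the ester by the magnesium amide formed in the flask gives the Weinreb amide. The conditions are cold and brief, and the trans-disubstituted dioxolane is the stable isomer, so C2 should not epimerise.

Step 3
Reactants: 6 (4S,5R)-5-ethenyl-N-methoxy-N,2,2-trimethyl-1,3-dioxolane-4-carboxamide; 7 tributyl[(methoxymethoxy)methyl]stannane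
Product: 8 1-[(4S,5R)-5-ethenyl-2,2-dimethyl-1,3-dioxolan-4-yl]-2-(methoxymethoxy)ethan-1-one
Conditions: 7 (1.3 equiv), nBuLi (1.25 equiv), THF, −78 °C, 15 min; then 6, −78 °C, 30 min; aq. NH4Cl
Reagents that add atoms: tributyl[(methoxymethoxy)methyl]stannane (7), CCCC[Sn](CCCC)(CCCC)COCOC
Why: Tin–lithium exchange gives LiCH2OCH2OCH3, which adds once to the N-methoxy-N-methylamide because the chelated tetrahedral intermediate holds until work-up (Weinreb ketone synthesis). C7 and its protected oxygen are installed together.

Step 4
Reactants: 8 1-[(4S,5R)-5-ethenyl-2,2-dimethyl-1,3-dioxolan-4-yl]-2-(methoxymethoxy)ethan-1-one; 9 methoxyallene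
Product: 11 (4S)-4-[(4S,5R)-5-ethenyl-2,2-dimethyl-1,3-dioxolan-4-yl]-4-hydroxy-5-(methoxymethoxy)pent-1-en-3-one, via allenyl carbinol 10 (not isolated)
Conditions: 9 (1.5 equiv), nBuLi (1.4 equiv), THF, −78 °C, 30 min; then 8, −78 °C, 1 h; then 1 M aq. HCl, THF, 0 °C, 30 min; product used without delay
Reagents that add atoms: methoxyallene (9), COC=C=C; water, O
Why: 1-Lithio-1-methoxyallene is an acryloyl anion equivalent that adds 1,2 to the ketone. Under Felkin–Anh control the C2–O bond of the dioxolane lies anti to the incoming nucleophile, which passes H-2, so the new C1–O bond is anti to C2–O in the C3–C2–C1–C6 zigzag (1S, cis in the later ring). Acid then protonates the central allene carbon, water adds and methanol leaves (enol ether hydrolysis), unveiling the vinyl ketone faster than the dioxolane or the O7 acetal hydrolyse at 0 °C.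

Step 5
Reactants: 11 (4S)-4-[(4S,5R)-5-ethenyl-2,2-dimethyl-1,3-dioxolan-4-yl]-4-hydroxy-5-(methoxymethoxy)pent-1-en-3-one
Product: 12 (3aS,4S,7aR)-4-hydroxy-4-[(methoxymethoxy)methyl]-2,2-dimethyl-3a,7a-dihydro-1,3-benzodioxol-5(4H)-one
Conditions: RuCl2(H2IMes)(PCy3)(=CHPh) (second-generation Grubbs catalyst, 5 mol%), CH2Cl2 (5 mM), 40 °C, argon sparge
Reagents that add atoms: none
Why: The benzylidene of the catalyst should first exchange with the electron-richer, unhindered C3 vinyl group (loss of styrene) to give a ruthenium alkylidene at C4. This alkylidene adds intramolecularly across the acryloyl C5=CH2 bond to a ruthenacyclobutane, whose cycloreversion forms C4=C5 and releases Ru=CH2, which carries the chain with loss of ethylene. The closest known reaction type is ring-closing metathesis of acyclic 1,7-dienes and dienones to cyclohexenes and cyclohexenones, including dienes bridged by a trans-dioxolane from tartaric acid. The one ring is closed as a six-membered carbocycle by metathesis of two terminal alkenes, trans-fused to the dioxolane, and the ring size forces the Z alkene. No stereocentre is formed; C1, C2 and C3 are spectators and none is epimerisable under these neutral conditions. The selectivity needed is ring closure over cross-metathesis and oligomerisation through the vinyl ketone: it should be secured by initiation at the allylic-ether alkene, by the reluctance of the electron-poor acryloyl group to homodimerise, by the quaternary C1 and the dioxolane, which restrict the rotamers about C1–C2 and C2–C3, and by the 5 mM dilution. The free tertiary hydroxyl and the O7 acetal are not expected to interfere with the ruthenium carbene.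

Step 6
Reactants: 12 (3aS,4S,7aR)-4-hydroxy-4-[(methoxymethoxy)methyl]-2,2-dimethyl-3a,7a-dihydro-1,3-benzodioxol-5(4H)-one
Product: 13 (3aS,7R,7aS)-7-hydroxy-3a-[(methoxymethoxy)methyl]-2,2-dimethyl-7,7a-dihydro-1,3-benzodioxol-4(3aH)-one
Conditions: (+)-camphor-10-sulfonic acid (0.1 equiv), dry acetone, rt; then Et3N
Reagents that add atoms: none
Why: Acid-catalysed acetal migration under thermodynamic control: opening of the strained trans-fused O2/O3 dioxolane leaves an oxocarbenium ion on O2 that the cis tertiary O1–H captures, and the cis-fused O1/O2 ketal is the stable isomer. O7 is blocked, so no other ketal can form, and O3–H is released as the only free hydroxyl; no C–O bond at a stereocentre is broken.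

Step 7
Reactants: 13 (3aS,7R,7aS)-7-hydroxy-3a-[(methoxymethoxy)methyl]-2,2-dimethyl-7,7a-dihydro-1,3-benzodioxol-4(3aH)-one; 14 benzoyl chloride
Product: 15 (3aS,7R,7aS)-3a-[(methoxymethoxy)methyl]-2,2-dimethyl-4-oxo-3a,4,7,7a-tetrahydro-1,3-benzodioxol-7-yl benzoate
Conditions: BzCl (1.5 equiv), pyridine, DMAP (0.1 equiv), CH2Cl2, 0 °C → rt
Reagents that add atoms: benzoyl chloride (14), O=C(Cl)c1ccccc1
Why: Nucleophile-catalysed O-acylation of the only free hydroxyl, so no regiochemical question arises. The mild amine base should not enolise the gamma-oxygenated enone.

Step 8
Reactants: 15 (3aS,7R,7aS)-3a-[(methoxymethoxy)methyl]-2,2-dimethyl-4-oxo-3a,4,7,7a-tetrahydro-1,3-benzodioxol-7-yl benzoate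
Product: 16 (1R,5S,6S)-5,6-dihydroxy-5-(hydroxymethyl)-4-oxocyclohex-2-en-1-yl benzoate
Conditions: CF3CO2H/H2O (9:1), 0 °C → rt
Reagents that add atoms: none
Why: Acid hydrolysis of the isopropylidene ketal and of the formaldehyde acetal on O7 in one operation. Benzoates are stable to aqueous acid of this strength, and acid-catalysed acyl migration between trans-disposed O3 and O2 is slow.

Step 9
Reactants: 16 (1R,5S,6S)-5,6-dihydroxy-5-(hydroxymethyl)-4-oxocyclohex-2-en-1-yl benzoate; 14 benzoyl chloride
Product: 17 zeylenone, [(1S,5R,6S)-5-(benzoyloxy)-1,6-dihydroxy-2-oxocyclohex-3-en-1-yl]methyl benzoate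
Conditions: BzCl (1.05 equiv), pyridine, CH2Cl2, −40 → −20 °C
Reagents that add atoms: benzoyl chloride (14), O=C(Cl)c1ccccc1
Why: Kinetically selective acylation of the primary O7–H. O2–H is secondary and flanked by the quaternary C1 and the benzoylated C3, and O1–H is tertiary, so one equivalent at low temperature should stop at the monoester.

Step 10
Reactants: 17 zeylenone, [(1S,5R,6S)-5-(benzoyloxy)-1,6-dihydroxy-2-oxocyclohex-3-en-1-yl]methyl benzoate; 18 acetic anhydride
Product: 19 2-O-acetylzeylenone, [(1S,5R,6S)-6-(acetyloxy)-5-(benzoyloxy)-1-hydroxy-2-oxocyclohex-3-en-1-yl]methyl benzoate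
Conditions: Ac2O (1.5 equiv), pyridine, CH2Cl2, 0 °C → rt
Reagents that add atoms: acetic anhydride (18), CC(=O)OC(C)=O
Why: Acetylation of the secondary O2–H. The tertiary O1–H next to the ketone is too hindered to react without a stronger acyl-transfer catalyst, so the free hydroxyl of the target is left in place.

## Compound list

1 | dimethyl (4S,5S)-2,2-dimethyl-1,3-dioxolane-4,5-dicarboxylate (dimethyl 2,3-O-isopropylidene-D-tartrate) | COC(=O)[C@H]1OC(C)(C)O[C@@H]1C(=O)OC | starting material
2 | methyltriphenylphosphonium bromide | C[P+](c1ccccc1)(c1ccccc1)c1ccccc1.[Br-] | starting material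
3 | methyl (4S,5S)-5-formyl-2,2-dimethyl-1,3-dioxolane-4-carboxylate | COC(=O)[C@H]1OC(C)(C)O[C@@H]1C=O | intermediate
4 | methyl (4S,5R)-5-ethenyl-2,2-dimethyl-1,3-dioxolane-4-carboxylate | COC(=O)[C@H]1OC(C)(C)O[C@@H]1C=C | intermediate
5 | N,O-dimethylhydroxylamine hydrochloride | CNOC.Cl | starting material
6 | (4S,5R)-5-ethenyl-N-methoxy-N,2,2-trimethyl-1,3-dioxolane-4-carboxamide | CON(C)C(=O)[C@H]1OC(C)(C)O[C@@H]1C=C | intermediate
7 | tributyl[(methoxymethoxy)methyl]stannane | CCCC[Sn](CCCC)(CCCC)COCOC | starting material
8 | 1-[(4S,5R)-5-ethenyl-2,2-dimethyl-1,3-dioxolan-4-yl]-2-(methoxymethoxy)ethan-1-one | C=C[C@H]1OC(C)(C)O[C@@H]1C(=O)COCOC | intermediate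
9 | methoxyallene (1-methoxypropa-1,2-diene) | COC=C=C | starting material
10 | (2S)-2-[(4S,5R)-5-ethenyl-2,2-dimethyl-1,3-dioxolan-4-yl]-3-methoxy-1-(methoxymethoxy)penta-3,4-dien-2-ol | C=C[C@H]1OC(C)(C)O[C@@H]1[C@@](O)(COCOC)C(OC)=C=C | intermediate
11 | (4S)-4-[(4S,5R)-5-ethenyl-2,2-dimethyl-1,3-dioxolan-4-yl]-4-hydroxy-5-(methoxymethoxy)pent-1-en-3-one | C=C[C@H]1OC(C)(C)O[C@@H]1[C@@](O)(COCOC)C(=O)C=C | intermediate
12 | (3aS,4S,7aR)-4-hydroxy-4-[(methoxymethoxy)methyl]-2,2-dimethyl-3a,7a-dihydro-1,3-benzodioxol-5(4H)-one (trans-fused O2/O3 ketal) | CC1(C)O[C@@H]2C=CC(=O)[C@](O)(COCOC)[C@H]2O1 | intermediate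
13 | (3aS,7R,7aS)-7-hydroxy-3a-[(methoxymethoxy)methyl]-2,2-dimethyl-7,7a-dihydro-1,3-benzodioxol-4(3aH)-one (cis-fused O1/O2 ketal, free O3–H) | CC1(C)O[C@H]2[C@H](O)C=CC(=O)[C@]2(O1)COCOC | intermediate
14 | benzoyl chloride | O=C(Cl)c1ccccc1 | starting material
15 | (3aS,7R,7aS)-3a-[(methoxymethoxy)methyl]-2,2-dimethyl-4-oxo-3a,4,7,7a-tetrahydro-1,3-benzodioxol-7-yl benzoate | CC1(C)O[C@H]2[C@H](OC(=O)c3ccccc3)C=CC(=O)[C@]2(O1)COCOC | intermediate
16 | (1R,5S,6S)-5,6-dihydroxy-5-(hydroxymethyl)-4-oxocyclohex-2-en-1-yl benzoate | O[C@H]1[C@H](OC(=O)c2ccccc2)C=CC(=O)[C@]1(O)CO | intermediate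
17 | zeylenone, [(1S,5R,6S)-5-(benzoyloxy)-1,6-dihydroxy-2-oxocyclohex-3-en-1-yl]methyl benzoate | O[C@H]1[C@H](OC(=O)c2ccccc2)C=CC(=O)[C@]1(O)COC(=O)c1ccccc1 | intermediate
18 | acetic anhydride | CC(=O)OC(C)=O | starting material
19 | 2-O-acetylzeylenone, [(1S,5R,6S)-6-(acetyloxy)-5-(benzoyloxy)-1-hydroxy-2-oxocyclohex-3-en-1-yl]methyl benzoate | CC(=O)O[C@H]1[C@H](OC(=O)c2ccccc2)C=CC(=O)[C@]1(O)COC(=O)c1ccccc1 | target

## Step count and least certain steps

Total step count: 10. Longest linear sequence: 10 steps (1 → 19); all other inputs are reagents.

Step 5 (key step). The most likely failure is slow ring closure: the trans-fused transition state is strained and the acryloyl alkene reacts sluggishly with the ruthenium alkylidene, so cross-metathesis to oligomers and catalyst decay may take over. The fallback takes the electron-poor alkene out of the metathesis. It sets out from 11, which is reduced 1,2 with NaBH4/CeCl3·7H2O in MeOH at −78 °C (Luche reduction) to the divinyl carbinol F1, both C6 epimers. F1 is closed with the same RuCl2(H2IMes)(PCy3)(=CHPh) catalyst, now joining two allylic-oxygen alkenes and with C6 tetrahedral, to the cyclohexenediol F2. The secondary allylic hydroxyl of F2 is then oxidised with Dess–Martin periodinane, the tertiary hydroxyl being inert and the C6 configuration irrelevant. The fallback comes back to the route at 12.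

Step 4. The most likely failure is poor facial selectivity: lithium chelated between the carbonyl oxygen and O2 of the dioxolane would deliver the allenyl anion to the face opposite to the Felkin–Anh one. The fallback reverses the order of the two additions and makes chelation the controlling element. It sets out from 6, which is acylated once by 1-lithio-1-methoxyallene (from 9 and nBuLi, THF, −78 °C) to the allenyl ketone F3. The magnesium reagent made from 7 (nBuLi, then MgBr2·OEt2) is then added in CH2Cl2/Et2O at −78 °C. With magnesium bridging the ketone oxygen and O2, the C7 nucleophile should enter past H-2 and so give the same 1S carbinol. The fallback comes back to the route at 10, which is hydrolysed as in step 4.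

Step 6. The most likely failure is loss of the ketal to adventitious water, or a stalled equilibration, because re-closure on the hindered, ketone-flanked tertiary O1 is slow. The fallback replaces migration by removal and re-installation. It sets out from 12, whose strained trans-ketal is hydrolysed in 80% aq. AcOH at rt (the O7 acetal survives) to the triol F4. F4 is ketalised under equilibrating conditions (2,2-dimethoxypropane, (+)-camphor-10-sulfonic acid, acetone), where only the cis O1/O2 pair can give an unstrained dioxolane. The fallback comes back to the route at 13.

Step 1. The most likely failure is poor mono-selectivity of the hydride reduction (over-reduction to the alcohol and reduction of both esters) and loss of the hydrated aldehyde. The fallback differentiates the esters by hydrolysis instead. It sets out from 1: KOH (1.0 equiv) in MeOH gives the mono acid F5, BH3·SMe2 in THF reduces the acid and not the ester to the hydroxy ester F6, and Swern oxidation gives the aldehyde. The fallback comes back to the route at 3, which is methylenated with the ylide from 2 to 4.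

Step 8. The most likely failure is incomplete cleavage of the O7 acetal, or migration or loss of the O3 benzoate under the acid strength that the acetal needs. The fallback removes the acid-labile groups before any ester is present. It sets out from 13, which is hydrolysed with 3 M aq. HCl/THF to the tetraol F7. F7 is benzoylated with BzCl (2.1 equiv) in pyridine/CH2Cl2 at −40 °C at the primary O7 and the allylic O3, leaving the flanked O2 and the tertiary O1. This relies on kinetic regioselectivity, which is why it is the fallback and not the main line. It comes back to the route at 17.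

## Further compounds

F1 | step 5 | divinyl carbinol from 1,2-reduction of 11 at C6 (both C6 epimers), 4-[(4S,5R)-5-ethenyl-2,2-dimethyl-1,3-dioxolan-4-yl]-5-(methoxymethoxy)pent-1-ene-3,4-diol | C=C[C@H]1OC(C)(C)O[C@@H]1[C@@](O)(COCOC)C(O)C=C
F2 | step 5 | cyclohexenediol, the C6 alcohol of 12 (both C6 epimers), trans-fused O2/O3 ketal | CC1(C)O[C@@H]2C=CC(O)[C@](O)(COCOC)[C@H]2O1
F3 | step 4 | 1-[(4S,5R)-5-ethenyl-2,2-dimethyl-1,3-dioxolan-4-yl]-2-methoxybuta-2,3-dien-1-one | C=C[C@H]1OC(C)(C)O[C@@H]1C(=O)C(OC)=C=C
F4 | step 6 | (4R,5S,6S)-4,5,6-trihydroxy-6-[(methoxymethoxy)methyl]cyclohex-2-en-1-one | O[C@H]1[C@H](O)C=CC(=O)[C@]1(O)COCOC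
F5 | step 1 | (4S,5S)-5-(methoxycarbonyl)-2,2-dimethyl-1,3-dioxolane-4-carboxylic acid | COC(=O)[C@H]1OC(C)(C)O[C@@H]1C(=O)O
F6 | step 1 | methyl (4S,5R)-5-(hydroxymethyl)-2,2-dimethyl-1,3-dioxolane-4-carboxylate | COC(=O)[C@H]1OC(C)(C)O[C@@H]1CO
F7 | step 8 | (4R,5S,6S)-4,5,6-trihydroxy-6-(hydroxymethyl)cyclohex-2-en-1-one | O[C@H]1[C@H](O)C=CC(=O)[C@]1(O)CO
A1 | alternative 1 | (1-hydroxy-4-oxocyclohexa-2,5-dien-1-yl)methyl benzoate (achiral p-quinol) | O=C1C=CC(O)(COC(=O)c2ccccc2)C=C1
A2 | alternative 1 | cis-fused phenylboronate of the C1,C2-diol enone (carbonyl at C4, alkene C5=C6, benzoyloxymethyl on C1) | c1ccccc1B1O[C@H]2CC(=O)C=C[C@@]2(COC(=O)c2ccccc2)O1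
A3 | alternative 2 | (3aS,7aS)-4-bromo-2,2-dimethyl-3a,7a-dihydro-1,3-benzodioxole (bromodiene cis-diol acetonide) | CC1(C)O[C@H]2C=CC=C(Br)[C@H]2O1
A4 | alternative 2 | bridgehead-bromo endoperoxide acetonide (2,3-dioxabicyclo[2.2.2]octene, peroxide anti to the ketal) | CC1(C)O[C@H]2[C@H]3C=C[C@](Br)(OO3)[C@H]2O1
A5 | alternative 2 | (3aS,7R,7aS)-7-hydroxy-2,2-dimethyl-7,7a-dihydro-1,3-benzodioxol-4(3aH)-one | CC1(C)O[C@H]2[C@H](O)C=CC(=O)[C@H]2O1
A6 | alternative 3 | 3-O-acetyl-1,5-anhydro-2,4-di-O-benzoyl-6,7-dideoxy-D-arabino-hepta-1,6-dienitol (2-benzoyloxy glycal with vinyl on sugar C5) | O1C=C(OC(=O)c2ccccc2)[C@@H](OC(C)=O)[C@H](OC(=O)c2ccccc2)[C@H]1C=C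
A7 | alternative 3 | 2-acetoxy-1,3-bis(benzoyloxy)cyclohex-4-ene-1-carbaldehyde (target numbering, 1S,2S,3R arrangement of the target) | CC(=O)O[C@H]1[C@H](OC(=O)c2ccccc2)C=CC[C@]1(OC(=O)c1ccccc1)C=O
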